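## Retrosynthetic overview

1. Locants: ring A carries its oxygen para to the biaryl bond (C1' biaryl, C3' side chain, C4' O, C6' CH3). Ring B carries its oxygen ortho to the biaryl bond (C1 biaryl, C2 O, C3 side chain, C6 CH3).
2. Feature: both stereocentres are benzylic CH(CH3) carbons, one on C3' of ring A and one on C3 of ring B. Each lies ortho to a ring oxygen and is bonded to the first CH2 of a 4-methylpent-3-enyl chain.
3. After unmasking the two phenols from their methyl ethers, both C(benzylic)–CH2 bonds are cut together. This leads to a stereorandom bis(1-chloroethyl) biaryl and two equivalents of (4-methylpent-3-enyl)zinc bromide (twofold enantioconvergent Negishi coupling).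
4. The bis-chloride comes from the divinyl biaryl by HCl addition, the diene from the dialdehyde by Wittig methylenation, and the dialdehyde from the biphenyldiol by phenoxide-directed ortho-formylation at C3 and C3'.
5. The C1–C1' bond is made first by Suzuki–Miyaura coupling. No ring is formed in the route, since both benzene rings are bought.

Key step: step 8

Assumption: the tri-ortho-substituted biaryl axis (CH3/H against CH3/O) has no descriptor in the target and is taken to rotate at the temperature of the last step, so it is not controlled; intermediates may appear as rotamer pairs.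

Assumption: (R,R)-i-Pr-pybox is written as the ligand enantiomer that leads to (S) carbons; the sense is to be checked on a one-ring model chloride first, and the equally available mirror-image ligand is used if the check demands it.

## Route

Step 1
Reactants: 1 4-bromo-3-methylanisole; 2 (2-methoxy-6-methylphenyl)boronic acid (1.5 equiv)
Product: 3 2,4'-dimethoxy-6,6'-dimethyl-1,1'-biphenyl
Conditions: Pd(OAc)2 (2 mol %), SPhos (4 mol %), K3PO4, PhMe/H2O (10:1), 100 °C
Reagents that add atoms: none
Why: Suzuki–Miyaura coupling, in which the bulky electron-rich biarylphosphine speeds oxidative addition into the electron-rich bromide and bond formation at a tri-ortho-substituted axis, while the excess of 2 offsets protodeboronation.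

Step 2
Reactants: 3 2,4'-dimethoxy-6,6'-dimethyl-1,1'-biphenyl
Product: 4 6,6'-dimethyl-[1,1'-biphenyl]-2,4'-diol
Conditions: BBr3 (3 equiv), CH2Cl2, −78 °C → rt; then H2O
Reagents that add atoms: none
Why: Lewis-acid cleavage of aryl methyl ethers (bromide attacks the O-methyl carbon of the boron-complexed ether) frees both phenols, which step 3 needs as ortho-directing groups, and nothing else in 3 is sensitive.

Step 3
Reactants: 4 6,6'-dimethyl-[1,1'-biphenyl]-2,4'-diol
Product: 5 2,4'-dihydroxy-6,6'-dimethyl-[1,1'-biphenyl]-3,3'-dicarbaldehyde
Conditions: anhydrous MgCl2, Et3N, (CH2O)n (excess), MeCN, reflux; then 1 M HCl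
Reagents that add atoms: paraformaldehyde (as formaldehyde), C=O
Why: Casnati–Skattebøl ortho-formylation, in which each magnesium phenoxide delivers coordinated formaldehyde to an ortho carbon only and a second formaldehyde oxidises the benzylic alkoxide by hydride transfer; ring B has one free ortho position (C3), and on ring A the open C3' is preferred to C5', which is wedged between the oxygen and the 6'-methyl group.

Step 4
Reactants: 5 2,4'-dihydroxy-6,6'-dimethyl-[1,1'-biphenyl]-3,3'-dicarbaldehyde
Product: 6 2,4'-dimethoxy-6,6'-dimethyl-[1,1'-biphenyl]-3,3'-dicarbaldehyde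
Conditions: MeI, K2CO3, DMF, rt → 40 °C
Reagents that add atoms: iodomethane, CI
Why: Williamson ether synthesis (SN2 of the phenoxides on MeI) in a dipolar aprotic solvent overcomes the hydrogen-bonded salicylaldehyde OH groups, and methyl ethers are chosen because they withstand HCl, organozinc reagents and low-valent nickel.

Step 5
Reactants: 6 2,4'-dimethoxy-6,6'-dimethyl-[1,1'-biphenyl]-3,3'-dicarbaldehyde
Product: 7 3,3'-diethenyl-2,4'-dimethoxy-6,6'-dimethyl-1,1'-biphenyl
Conditions: MePPh3Br, KOt-Bu, THF, 0 °C → rt
Reagents that add atoms: methyltriphenylphosphonium bromide, C[P+](c1ccccc1)(c1ccccc1)c1ccccc1.[Br-]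
Why: Wittig methylenation of two non-enolisable aryl aldehydes with the unstabilised ylide is dependable next to ortho substituents and gives a storable diene without stereocentres that can be purified fully before the labile stage.

Step 6
Reactants: 7 3,3'-diethenyl-2,4'-dimethoxy-6,6'-dimethyl-1,1'-biphenyl
Product: 8 3,3'-bis(1-chloroethyl)-2,4'-dimethoxy-6,6'-dimethyl-1,1'-biphenyl (mixture of all stereoisomers)
Conditions: dry HCl (g), CH2Cl2, 0 °C; volatiles removed cold in vacuo; taken up in DMA and used at once
Reagents that add atoms: hydrogen chloride, Cl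
Why: Markovnikov electrophilic hydrochlorination, in which protonation of each vinyl group gives the benzylic cation stabilised by the ortho-methoxy and para-methyl groups and chloride collapses on it; only gas and solvent have to be removed, so the labile bis-chloride is obtained without aqueous work-up or chromatography, and its lack of stereochemical definition does not matter for step 8.

Step 7
Reactants: 9 5-bromo-2-methylpent-2-ene
Product: 10 (4-methylpent-3-en-1-yl)zinc bromide (titrated solution in DMA)
Conditions: Zn dust (1.5 equiv), I2 (5 mol %), DMA, 70 °C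
Reagents that add atoms: zinc, [Zn]
Why: Direct oxidative insertion of iodine-activated zinc into a primary C–Br bond in a polar amide solvent leaves the trisubstituted alkene untouched, and any cyclopropylcarbinyl excursion of the homoallylic radical reopens to the same chain.

Step 8
Reactants: 8 3,3'-bis(1-chloroethyl)-2,4'-dimethoxy-6,6'-dimethyl-1,1'-biphenyl; 10 (4-methylpent-3-en-1-yl)zinc bromide (3.2 equiv)
Product: 13 2,4'-dimethoxy-6,6'-dimethyl-3,3'-bis[(2S)-6-methylhept-5-en-2-yl]-1,1'-biphenyl, via ring-A-coupled monochloride 11 (not isolated), via ring-B-coupled monochloride 12 (not isolated)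
Conditions: NiBr2·diglyme (20 mol %), (R,R)-i-Pr-pybox (26 mol %), DMA, 0 °C, 8 added last
Reagents that add atoms: none
Why: A monovalent nickel–pybox halide abstracts chlorine from a benzylic C–Cl bond, the planar benzylic radical is captured by the divalent alkylnickel–pybox complex formed from 10 by transmetalation, and reductive elimination from the trivalent dialkylnickel species forms the C(benzylic)–CH2 bond and returns monovalent nickel; the cycle runs once on 8 and once more on the monochlorides 11 and 12. The closest known reaction type is this same enantioconvergent nickel/pybox Negishi alkyl–alkyl coupling of racemic secondary benzylic halides with primary alkylzinc halides, applied here at two sites of one molecule, and no ring is closed. As each radical has shed the configuration of its chloride, every stereoisomer of 8 is funnelled to the same product, and each new stereocentre (the benzylic carbon on C3' of ring A and the one on C3 of ring B) is fixed by the C2-symmetric ligand, whose isopropyl groups tell the flat aryl group from the methyl group when the radical binds to nickel and the bond is formed. The step needs catalyst control over any bias from the centre set first and from the biaryl axis; the two benzylic carbons lie on different rings, seven bonds apart, so each should be set independently, and selecting twice raises the enantiomeric purity of the (S,S) product while the errors collect in the (R,S) and (S,R) diastereomers. Chemoselectivity is secured by the weak, donor-activated benzylic C–Cl bonds, which react far faster than the aryl C–OCH3 bonds, while the trisubstituted alkene of 10 is too hindered to insert and a three-membered ring closure of the homoallyl unit would only be degenerate. Running at 0 °C with the chloride added last keeps ionisation, loss of HCl and uncatalysed racemic alkylation slow.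

Step 9
Reactants: 13 2,4'-dimethoxy-6,6'-dimethyl-3,3'-bis[(2S)-6-methylhept-5-en-2-yl]-1,1'-biphenyl
Product: 14 6,6'-dimethyl-3,3'-bis[(2S)-6-methylhept-5-en-2-yl]-[1,1'-biphenyl]-2,4'-diol (target)
Conditions: NaSEt (excess), degassed DMF, 140 °C; then 1 M HCl
Reagents that add atoms: none
Why: Nucleophilic SN2 demethylation of aryl methyl ethers by ethanethiolate touches only the O-methyl carbons, so the acid-sensitive trisubstituted alkenes and the non-acidic benzylic stereocentres stay as they are.

## Compound list

1 | 4-bromo-3-methylanisole | COc1ccc(Br)c(C)c1 | starting material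
2 | (2-methoxy-6-methylphenyl)boronic acid | COc1cccc(C)c1B(O)O | starting material
3 | 2,4'-dimethoxy-6,6'-dimethyl-1,1'-biphenyl | COc1ccc(-c2c(C)cccc2OC)c(C)c1 | intermediate
4 | 6,6'-dimethyl-[1,1'-biphenyl]-2,4'-diol | Oc1ccc(-c2c(C)cccc2O)c(C)c1 | intermediate
5 | 2,4'-dihydroxy-6,6'-dimethyl-[1,1'-biphenyl]-3,3'-dicarbaldehyde | O=Cc1cc(-c2c(C)ccc(C=O)c2O)c(C)cc1O | intermediate
6 | 2,4'-dimethoxy-6,6'-dimethyl-[1,1'-biphenyl]-3,3'-dicarbaldehyde | O=Cc1cc(-c2c(C)ccc(C=O)c2OC)c(C)cc1OC | intermediate
7 | 3,3'-diethenyl-2,4'-dimethoxy-6,6'-dimethyl-1,1'-biphenyl | C=Cc1cc(-c2c(C)ccc(C=C)c2OC)c(C)cc1OC | intermediate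
8 | 3,3'-bis(1-chloroethyl)-2,4'-dimethoxy-6,6'-dimethyl-1,1'-biphenyl, all stereoisomers | CC(Cl)c1cc(-c2c(C)ccc(C(C)Cl)c2OC)c(C)cc1OC | intermediate
9 | 5-bromo-2-methylpent-2-ene | CC(C)=CCCBr | starting material
10 | (4-methylpent-3-en-1-yl)zinc bromide | CC(C)=CCC[Zn]Br | intermediate
11 | 3-(1-chloroethyl)-2,4'-dimethoxy-6,6'-dimethyl-3'-[(2S)-6-methylhept-5-en-2-yl]-1,1'-biphenyl, both epimers at the C–Cl carbon | CC(C)=CCC[C@H](C)c1cc(-c2c(C)ccc(C(C)Cl)c2OC)c(C)cc1OC | intermediate
12 | 3'-(1-chloroethyl)-2,4'-dimethoxy-6,6'-dimethyl-3-[(2S)-6-methylhept-5-en-2-yl]-1,1'-biphenyl, both epimers at the C–Cl carbon | CC(Cl)c1cc(-c2c(C)ccc([C@@H](C)CCC=C(C)C)c2OC)c(C)cc1OC | intermediate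
13 | 2,4'-dimethoxy-6,6'-dimethyl-3,3'-bis[(2S)-6-methylhept-5-en-2-yl]-1,1'-biphenyl | CC(C)=CCC[C@H](C)c1cc(-c2c(C)ccc([C@@H](C)CCC=C(C)C)c2OC)c(C)cc1OC | intermediate
14 | 6,6'-dimethyl-3,3'-bis[(2S)-6-methylhept-5-en-2-yl]-[1,1'-biphenyl]-2,4'-diol | CC(C)=CCC[C@H](C)c1cc(-c2c(C)ccc([C@@H](C)CCC=C(C)C)c2O)c(C)cc1O | target

## Step count and risks

Total step count: 9.
Longest linear sequence: 8 steps (steps 1–6, 8 and 9). Step 7 runs in parallel.

**1. Step 8.**
- Facial discrimination at acyclic benzylic radicals that carry an ortho-methoxy group may be too weak. The resulting (R,S) and (S,R) diastereomers would be hard to remove because the centres are remote.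
- Ionisation or solvolysis of the chloride in DMA, loss of HCl, radical dimerisation, or stalling after the first coupling may also erode the result.
- The fallback sets out from 7 and comes back at 13, and it makes the benzylic stereocentres from the other side.
- Nickel-catalysed asymmetric hydrovinylation of both vinyl groups with ethylene should give 3,3'-bis[(2S)-but-3-en-2-yl]-2,4'-dimethoxy-6,6'-dimethyl-1,1'-biphenyl F1. Conditions are [Ni(C3H5)Br]2, a BINOL-derived phosphoramidite bearing a bis(1-phenylethyl)amino group in the enantiomer that gives (S), Na[B(3,5-(CF3)2C6H3)4] and CH2Cl2 at low temperature.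
- Hydroboration of its two monosubstituted alkenes with 9-BBN-H in THF gives 3,3'-bis[(2S)-4-(9-borabicyclo[3.3.1]nonan-9-yl)butan-2-yl]-2,4'-dimethoxy-6,6'-dimethyl-1,1'-biphenyl F2.
- F2 is coupled in the same flask with 1-bromo-2-methylprop-1-ene (PdCl2(dppf), aqueous NaOH, THF/DMF) in a B-alkyl Suzuki–Miyaura reaction to give 13.

**2. Step 6.**
- Addition of HCl to the less activated ring-B vinyl group may stay incomplete.
- Acid may start cationic oligomerisation of the electron-rich styrene units.
- The product may lose HCl again on concentration.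
- The fallback sets out from 6 and comes back at 8, replacing alkene addition by substitution at an alcohol.
- Addition of MeMgBr (THF, 0 °C) to both aldehydes gives 3,3'-bis(1-hydroxyethyl)-2,4'-dimethoxy-6,6'-dimethyl-1,1'-biphenyl F3 as a stereoisomer mixture.
- Deoxychlorination of F3 with SOCl2 (CH2Cl2, 0 °C, evaporation only) delivers 8.

**3. Step 3.**
- The second formylation may stall at the hindered ring-B phenoxide.
- Some attack may occur at C5' of ring A.
- Long heating may convert the phenols into methoxymethyl ethers.
- The fallback sets out from 4 and comes back at 5, separating C–C bond formation from oxidation.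
- Phenylboronic-acid-templated ortho-hydroxymethylation (PhB(OH)2, paraformaldehyde, catalytic propionic acid, toluene, reflux with removal of water) gives 7,7'-dimethyl-2,2'-diphenyl-4H,4'H-6,8'-bi(1,3,2-benzodioxaborinine) F4.
- Exchange with propane-1,3-diol releases 3,3'-bis(hydroxymethyl)-6,6'-dimethyl-[1,1'-biphenyl]-2,4'-diol F5.
- Selective benzylic oxidation of F5 with MnO2 (CH2Cl2, rt) gives 5.

## Further compounds

F1 | step 8 | 3,3'-bis[(2S)-but-3-en-2-yl]-2,4'-dimethoxy-6,6'-dimethyl-1,1'-biphenyl | C=C[C@H](C)c1cc(-c2c(C)ccc([C@@H](C)C=C)c2OC)c(C)cc1OC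
F2 | step 8 | 3,3'-bis[(2S)-4-(9-borabicyclo[3.3.1]nonan-9-yl)butan-2-yl]-2,4'-dimethoxy-6,6'-dimethyl-1,1'-biphenyl | C1CCC2CCCC1B2CC[C@H](C)c1cc(-c2c(C)ccc([C@@H](C)CCB3C4CCCC3CCC4)c2OC)c(C)cc1OC
F3 | step 6 | 3,3'-bis(1-hydroxyethyl)-2,4'-dimethoxy-6,6'-dimethyl-1,1'-biphenyl, all stereoisomers | CC(O)c1cc(-c2c(C)ccc(C(C)O)c2OC)c(C)cc1OC
F4 | step 3 | 7,7'-dimethyl-2,2'-diphenyl-4H,4'H-6,8'-bi(1,3,2-benzodioxaborinine) | C1OB(c2ccccc2)Oc2cc(C)c(-c3c(C)ccc4c3OB(c3ccccc3)OC4)cc21
F5 | step 3 | 3,3'-bis(hydroxymethyl)-6,6'-dimethyl-[1,1'-biphenyl]-2,4'-diol | OCc1cc(-c2c(C)ccc(CO)c2O)c(C)cc1O
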